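**Retrosynthetic overview**

1. Locants: C1' is the diaryl methine, C2' and C3' are the methyl-bearing carbons, C4' is the benzylic CH2; ring A is the phloroglucinol, ring B the aryl on C1', ring C the aryl on C4'. The plan rests on the para-hydroxyl of ring B, which makes C1' the electrophilic end of a p-quinone methide, and on C2'/C3' being the α- and β-carbons of a crotonate whose carbonyl carbon ends as the C2' methyl.
2. Last disconnection: the ring A–C(=O) bond (Houben–Hoesch acylation of pentaphenol 19 with nitrile 20). Before it come the four benzyl ethers and the C2' methyl, traced back through CH2I and CH2OH to the acyl carbon of N-acyl oxazolidinone 15.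
3. Key disconnections, made in one operation: C3'–C4' (conjugate addition of the copper reagent from benzylic Grignard 5 to crotonyl imide 3) and C1'–C2' (1,6-addition of the resulting enolate to quinone methide 14). All three stereocentres arise here.
4. Quinone methide 14 comes from silyl ether acetate 11, itself made from 2,4,6-tris(benzyloxy)phenyllithium and 4-silyloxybenzaldehyde 8.
5. Ring formation: none. Rings A, B and C are bought as arenes; ring A is joined to ring B in step 4, ring C and the stereotriad are added in step 5, and ring A is acylated last.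

Key step: step 5

Assumption: commercial crotonyl chloride is used as its (E)-isomer (imide 3 is purified by crystallisation), and compounds 6, 8 and 20 are taken as catalogue materials.

**Route**

Step 1
Reactants: 1 (S)-4-benzyloxazolidin-2-one; 2 (E)-crotonyl chloride
Product: 3 (S)-4-benzyl-3-[(E)-but-2-enoyl]oxazolidin-2-one
Conditions: n-BuLi, THF, −78 °C; then 2, −78 → 0 °C
Reagents that add atoms: none
Why: N-acylation of the lithiated oxazolidinone by the acid chloride (standard Evans imide formation) proceeds at −78 °C without touching the (E)-alkene or the auxiliary stereocentre.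

Step 2
Reactants: 4 4-(benzyloxy)benzyl chloride
Product: 5 4-(benzyloxy)benzylmagnesium chloride (THF solution, titrated)
Conditions: Mg turnings (excess, I2-activated), THF, 0 °C → rt, slow addition at high dilution
Reagents that add atoms: magnesium, [Mg]
Why: Magnesium inserts into the benzylic C–Cl bond (Grignard formation), the aryl benzyl ether being inert, and slow addition over excess metal holds back Wurtz coupling.

Step 3
Reactants: 6 1,3,5-tris(benzyloxy)benzene
Product: 7 2-bromo-1,3,5-tris(benzyloxy)benzene
Conditions: NBS (1.0 equiv), CH2Cl2, −78 → 0 °C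
Reagents that add atoms: N-bromosuccinimide, O=C1CCC(=O)N1Br
Why: Electrophilic aromatic bromination of the symmetrical, strongly activated trialkoxybenzene, whose three free positions are equivalent, should stop at the monobromide with one equivalent of NBS at low temperature.

Step 4
Reactants: 7 2-bromo-1,3,5-tris(benzyloxy)benzene; 8 4-(tert-butyldimethylsilyloxy)benzaldehyde
Product: 11 [4-(tert-butyldimethylsilyloxy)phenyl][2,4,6-tris(benzyloxy)phenyl]methyl acetate (racemic), via 2,4,6-tris(benzyloxy)phenyllithium 9 (not isolated), via lithium alkoxide 10 (not isolated)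
Conditions: n-BuLi, THF, −78 °C; 8, −78 °C; Ac2O, DMAP (cat.), −78 → 0 °C; NaHCO3 work-up, Et3N-deactivated silica
Reagents that add atoms: acetic anhydride, CC(=O)OC(C)=O
Why: Bromine–lithium exchange gives the aryllithium, which adds 1,2 to the aldehyde, and the alkoxide is acetylated in the same flask so that the acid-labile carbinol is never isolated; the new carbinol centre is racemic and is erased when the quinone methide is formed.

Step 5
Reactants: 3 (S)-4-benzyl-3-[(E)-but-2-enoyl]oxazolidin-2-one; 5 4-(benzyloxy)benzylmagnesium chloride; 11 [4-(tert-butyldimethylsilyloxy)phenyl][2,4,6-tris(benzyloxy)phenyl]methyl acetate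
Product: 15 (4S)-4-benzyl-3-[(2R,3S)-4-[4-(benzyloxy)phenyl]-2-[(R)-(4-hydroxyphenyl)[2,4,6-tris(benzyloxy)phenyl]methyl]-3-methylbutanoyl]oxazolidin-2-one, via 4-(benzyloxy)benzylcopper 12 (not isolated), via chloromagnesium Z-enolate 13 (not isolated), via quinone methide 14 (not isolated)
Conditions: CuBr·SMe2 (1.3 equiv), 5 (1.3 equiv), THF/Me2S, −40 °C; 3, −78 → −20 °C; then 14 [second flask: 11 (2 equiv), (Me2N)3S+ Me3SiF2− (TASF), THF, −40 °C] by cannula at −78 °C, → −30 °C; aq NH4Cl
Reagents that add atoms: none
Why: Proposed new method: the benzylcopper reagent 12 adds to the β-carbon of the magnesium-chelated s-cis imide 3 (C3'–C4' bond), and the chelated Z-enolate 13 is intercepted before protonation by 1,6-addition to the exocyclic carbon of quinone methide 14 (C1'–C2' bond), driven by aromatisation to the ring B phenoxide; no ring is closed. The closest known reaction types are the CuBr·SMe2-mediated addition of Grignard reagents to N-enoyl oxazolidinones with in situ capture of the enolate by an electrophile such as N-bromosuccinimide, and the 1,6-addition of enolates to p-quinone methides. C3' is set by the auxiliary: its 4-benzyl group covers one face of the chelated enoyl unit and the copper reagent enters from the other, which gives 3'S. C2' is set by the same element, because the chelated Z-enolate offers the same open face to the quinone methide, so the two new carbon substituents end up syn across the former double bond and C2' has the configuration of the target once the acyl carbon is reduced to methyl. C1' depends on the relative topicity of enolate and methide faces: the open transition state expected to be lowest places the methide hydrogen in the crowded sector between the imide carbon and C3', turns the twisted ortho-disubstituted ring A away from the chelate and the oxazolidinone, and leaves the flat quinoid ring beside the imide carbon, which leads to 1'R, but this is the least secure element. The step needs C-attack of the enolate at the exocyclic methide carbon in preference to capture of 14 by residual organocopper or proton transfer, which is secured by the aromatisation that only 1,6-attack provides, by the two-point chelate that keeps the enolate C-nucleophilic, by using the copper reagent in slight excess only and the methide in excess, and by generating 14 with an anhydrous fluoride source.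

Step 6
Reactants: 15 the N-acyl oxazolidinone from step 5
Product: 16 (2R,3S)-4-[4-(benzyloxy)phenyl]-2-[(R)-(4-hydroxyphenyl)[2,4,6-tris(benzyloxy)phenyl]methyl]-3-methylbutan-1-ol
Conditions: LiBH4 (excess), MeOH, THF, 0 °C → rt
Reagents that add atoms: none
Why: Reductive cleavage of the N-acyl oxazolidinone: borohydride attacks the lithium-chelated exocyclic imide carbonyl and reduces it to the primary alcohol while releasing the auxiliary, under conditions that leave C2', the benzyl ethers and the phenoxide untouched.

Step 7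
Reactants: 16 the primary alcohol
Product: 17 4-[(1R,2R,3S)-4-[4-(benzyloxy)phenyl]-2-(iodomethyl)-3-methyl-1-[2,4,6-tris(benzyloxy)phenyl]butyl]phenol
Conditions: I2, PPh3, imidazole, CH2Cl2, 0 °C → rt
Reagents that add atoms: iodine, II
Why: Garegg–Samuelsson (Appel-type) iodination: the primary alcohol is activated as an alkoxyphosphonium ion and displaced by iodide, whereas the ring B phenol cannot be substituted and is returned on work-up; no stereocentre is involved.

Step 8
Reactants: 17 the primary iodide
Product: 18 4-[(1R,2R,3S)-4-[4-(benzyloxy)phenyl]-2,3-dimethyl-1-[2,4,6-tris(benzyloxy)phenyl]butyl]phenol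
Conditions: Bu3SnH, AIBN (cat.), toluene, 80 °C
Reagents that add atoms: none
Why: Radical chain dehalogenation: the tributylstannyl radical abstracts iodine and the primary alkyl radical takes hydrogen from the tin hydride, neutral conditions that cannot epimerise C1', C2' or C3' and do not affect benzyl ethers.

Step 9
Reactants: 18 the tetrabenzyl ether
Product: 19 2-[(1R,2R,3S)-1,4-bis(4-hydroxyphenyl)-2,3-dimethylbutyl]benzene-1,3,5-triol
Conditions: H2 (1 atm), Pd/C, EtOAc/MeOH, rt; product kept under argon and used directly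
Reagents that add atoms: none
Why: Hydrogenolysis of the four aryl benzyl ethers over palladium gives the free phenols; the C1' methine carries no C–O bond and its configuration is untouched.

Step 10
Reactants: 19 the pentaphenol; 20 3-(4-methoxyphenyl)propanenitrile
Product: 22 1-[3-[(1R,2R,3S)-1,4-bis(4-hydroxyphenyl)-2,3-dimethylbutyl]-2,4,6-trihydroxyphenyl]-3-(4-methoxyphenyl)propan-1-one (CNP0193401.1), via ketiminium chloride 21 (not isolated)
Conditions: ZnCl2, HCl (g), Et2O/1,4-dioxane, 0 °C → rt; then H2O, 60 °C
Reagents that add atoms: water, O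
Why: Houben–Hoesch acylation: the HCl/ZnCl2-activated nitrile attacks the phloroglucinol ring A, whose two free positions are equivalent, the monophenolic rings B and C being too weakly activated, and the ketiminium salt, which protects ring A from a second acylation, is hydrolysed to the aryl ketone.

**Compound list**

1 | (S)-4-benzyloxazolidin-2-one | O=C1OC[C@H](Cc2ccccc2)N1 | starting material
2 | (E)-crotonyl chloride | C/C=C/C(=O)Cl | starting material
3 | (S)-4-benzyl-3-[(E)-but-2-enoyl]oxazolidin-2-one | C/C=C/C(=O)N1[C@@H](Cc2ccccc2)COC1=O | intermediate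
4 | 4-(benzyloxy)benzyl chloride | ClCc1ccc(OCc2ccccc2)cc1 | starting material
5 | 4-(benzyloxy)benzylmagnesium chloride | Cl[Mg]Cc1ccc(OCc2ccccc2)cc1 | intermediate
6 | 1,3,5-tris(benzyloxy)benzene | c1ccccc1COc1cc(OCc2ccccc2)cc(OCc2ccccc2)c1 | starting material
7 | 2-bromo-1,3,5-tris(benzyloxy)benzene | Brc1c(OCc2ccccc2)cc(OCc2ccccc2)cc1OCc1ccccc1 | intermediate
8 | 4-(tert-butyldimethylsilyloxy)benzaldehyde | O=Cc1ccc(O[Si](C)(C)C(C)(C)C)cc1 | starting material
9 | 2,4,6-tris(benzyloxy)phenyllithium | [Li]c1c(OCc2ccccc2)cc(OCc2ccccc2)cc1OCc1ccccc1 | intermediate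
10 | lithium [4-(tert-butyldimethylsilyloxy)phenyl][2,4,6-tris(benzyloxy)phenyl]methoxide (racemic) | [Li]OC(c1ccc(O[Si](C)(C)C(C)(C)C)cc1)c1c(OCc2ccccc2)cc(OCc2ccccc2)cc1OCc1ccccc1 | intermediate
11 | [4-(tert-butyldimethylsilyloxy)phenyl][2,4,6-tris(benzyloxy)phenyl]methyl acetate (racemic) | CC(=O)OC(c1ccc(O[Si](C)(C)C(C)(C)C)cc1)c1c(OCc2ccccc2)cc(OCc2ccccc2)cc1OCc1ccccc1 | intermediate
12 | 4-(benzyloxy)benzylcopper | [Cu]Cc1ccc(OCc2ccccc2)cc1 | intermediate
13 | chloromagnesium (Z)-enolate of (S)-4-benzyl-3-[(3S)-4-(4-benzyloxyphenyl)-3-methylbutanoyl]oxazolidin-2-one | Cl[Mg]O/C(=C\[C@@H](C)Cc1ccc(OCc2ccccc2)cc1)N1[C@@H](Cc2ccccc2)COC1=O | intermediate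
14 | 4-[2,4,6-tris(benzyloxy)benzylidene]cyclohexa-2,5-dien-1-one | O=C1C=CC(=Cc2c(OCc3ccccc3)cc(OCc3ccccc3)cc2OCc2ccccc2)C=C1 | intermediate
15 | (4S)-4-benzyl-3-[(2R,3S)-4-[4-(benzyloxy)phenyl]-2-[(R)-(4-hydroxyphenyl)[2,4,6-tris(benzyloxy)phenyl]methyl]-3-methylbutanoyl]oxazolidin-2-one | c1ccccc1COc1cc(OCc2ccccc2)cc(OCc2ccccc2)c1[C@@H](c1ccc(O)cc1)[C@H](C(=O)N1[C@@H](Cc2ccccc2)COC1=O)[C@@H](C)Cc1ccc(OCc2ccccc2)cc1 | intermediate
16 | (2R,3S)-4-[4-(benzyloxy)phenyl]-2-[(R)-(4-hydroxyphenyl)[2,4,6-tris(benzyloxy)phenyl]methyl]-3-methylbutan-1-ol | c1ccccc1COc1cc(OCc2ccccc2)cc(OCc2ccccc2)c1[C@@H](c1ccc(O)cc1)[C@H](CO)[C@@H](C)Cc1ccc(OCc2ccccc2)cc1 | intermediate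
17 | 4-[(1R,2R,3S)-4-[4-(benzyloxy)phenyl]-2-(iodomethyl)-3-methyl-1-[2,4,6-tris(benzyloxy)phenyl]butyl]phenol | c1ccccc1COc1cc(OCc2ccccc2)cc(OCc2ccccc2)c1[C@@H](c1ccc(O)cc1)[C@H](CI)[C@@H](C)Cc1ccc(OCc2ccccc2)cc1 | intermediate
18 | 4-[(1R,2R,3S)-4-[4-(benzyloxy)phenyl]-2,3-dimethyl-1-[2,4,6-tris(benzyloxy)phenyl]butyl]phenol | c1ccccc1COc1cc(OCc2ccccc2)cc(OCc2ccccc2)c1[C@@H](c1ccc(O)cc1)[C@H](C)[C@@H](C)Cc1ccc(OCc2ccccc2)cc1 | intermediate
19 | 2-[(1R,2R,3S)-1,4-bis(4-hydroxyphenyl)-2,3-dimethylbutyl]benzene-1,3,5-triol | Oc1cc(O)cc(O)c1[C@@H](c1ccc(O)cc1)[C@H](C)[C@@H](C)Cc1ccc(O)cc1 | intermediate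
20 | 3-(4-methoxyphenyl)propanenitrile | COc1ccc(CCC#N)cc1 | starting material
21 | ketiminium chloride of the target ketone | COc1ccc(CCC(=[NH2+])c2c(O)cc(O)c([C@@H](c3ccc(O)cc3)[C@H](C)[C@@H](C)Cc3ccc(O)cc3)c2O)cc1.[Cl-] | intermediate
22 | 1-[3-[(1R,2R,3S)-1,4-bis(4-hydroxyphenyl)-2,3-dimethylbutyl]-2,4,6-trihydroxyphenyl]-3-(4-methoxyphenyl)propan-1-one | COc1ccc(CCC(=O)c2c(O)cc(O)c([C@@H](c3ccc(O)cc3)[C@H](C)[C@@H](C)Cc3ccc(O)cc3)c2O)cc1 | target

**Step count**

Total: 10 steps. Longest linear sequence: 8 steps (steps 3, 4, 5, 6, 7, 8, 9, 10, from 6).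

**Steps most likely to fail**

Step 5 (proposed new method). The enolate may be protonated, or may fail to bond to the hindered methide carbon before it decomposes. The methide may oligomerise or be consumed by residual organocopper. The topicity at C1' may be low or opposite to that needed. The fallback sets out from 3 and 5, uses 11 as the electrophile, and returns at 15. The copper-mediated conjugate addition is run alone and quenched with aq NH4Cl to give the β-branched imide (S)-4-benzyl-3-[(3S)-4-(4-benzyloxyphenyl)-3-methylbutanoyl]oxazolidin-2-one F1. Soft enolisation with TiCl4 and i-Pr2NEt in CH2Cl2 at −78 °C gives the chelated chlorotitanium Z-enolate F2. Acetate 11 is then added and ionised by the Lewis acid to the diarylmethyl cation F3. SN1-type alkylation of titanium imide enolates with ionisable electrophiles is established chemistry and takes place on the enolate face remote from the auxiliary benzyl group; it would give the tert-butyldimethylsilyl ether of 15, F4. Bu4NF buffered with AcOH in THF at 0 °C then frees the phenol and gives 15.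

Step 6. Hydride may attack the ring carbonyl of the oxazolidinone instead of the very hindered exocyclic carbonyl, opening the auxiliary to a hydroxy amide. The fallback sets out from 15 and returns at 16. LiOH/H2O2 in THF/H2O at 0 °C (lithium hydroperoxide, whose preference for the exocyclic carbonyl holds for hindered imides) gives (2R,3S)-4-[4-(benzyloxy)phenyl]-2-[(R)-(4-hydroxyphenyl)[2,4,6-tris(benzyloxy)phenyl]methyl]-3-methylbutanoic acid F5. BH3·SMe2 in THF then reduces the acid to 16.

Step 10. Under HCl/ZnCl2, ring A may be protonated at the carbon that bears C1', with cleavage or epimerisation at the benzylic C1' centre, and the nitrile may be lost to imidate formation on the phenols. The fallback sets out from 18 and returns at 22. Friedel–Crafts acylation of the still benzylated ring A with 3-(4-methoxyphenyl)propanoyl chloride (2.2 equiv) and SnCl4 in CH2Cl2 at −78 °C also esterifies the ring B phenol and gives the keto ester F6. K2CO3 in MeOH cleaves the aryl ester to the ketone 1-[2,4,6-tris(benzyloxy)-3-[(1R,2R,3S)-4-[4-(benzyloxy)phenyl]-1-(4-hydroxyphenyl)-2,3-dimethylbutyl]phenyl]-3-(4-methoxyphenyl)propan-1-one F7. Hydrogenolysis (H2, Pd/C, EtOAc/MeOH) removes the four benzyl ethers and gives 22; a benzyl ether lost next to the new ketone under the Lewis acid would be of no consequence.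

**Further compounds**

F1 | step 5 | (S)-4-benzyl-3-[(3S)-4-(4-benzyloxyphenyl)-3-methylbutanoyl]oxazolidin-2-one | O=C(C[C@@H](C)Cc1ccc(OCc2ccccc2)cc1)N1[C@@H](Cc2ccccc2)COC1=O
F2 | step 5 | chlorotitanium (Z)-enolate of F1 | Cl[Ti](Cl)(Cl)O/C(=C\[C@@H](C)Cc1ccc(OCc2ccccc2)cc1)N1[C@@H](Cc2ccccc2)COC1=O
F3 | step 5 | [4-(tert-butyldimethylsilyloxy)phenyl][2,4,6-tris(benzyloxy)phenyl]methyl cation | [CH+](c1ccc(O[Si](C)(C)C(C)(C)C)cc1)c1c(OCc2ccccc2)cc(OCc2ccccc2)cc1OCc1ccccc1
F4 | step 5 | tert-butyldimethylsilyl ether of 15 | c1ccccc1COc1cc(OCc2ccccc2)cc(OCc2ccccc2)c1[C@@H](c1ccc(O[Si](C)(C)C(C)(C)C)cc1)[C@H](C(=O)N1[C@@H](Cc2ccccc2)COC1=O)[C@@H](C)Cc1ccc(OCc2ccccc2)cc1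
F5 | step 6 | (2R,3S)-4-[4-(benzyloxy)phenyl]-2-[(R)-(4-hydroxyphenyl)[2,4,6-tris(benzyloxy)phenyl]methyl]-3-methylbutanoic acid | c1ccccc1COc1cc(OCc2ccccc2)cc(OCc2ccccc2)c1[C@@H](c1ccc(O)cc1)[C@H](C(=O)O)[C@@H](C)Cc1ccc(OCc2ccccc2)cc1
F6 | step 10 | ring A ketone of 18 with the ring B phenol esterified by 3-(4-methoxyphenyl)propanoic acid | COc1ccc(CCC(=O)c2c(OCc3ccccc3)cc(OCc3ccccc3)c([C@@H](c3ccc(OC(=O)CCc4ccc(OC)cc4)cc3)[C@H](C)[C@@H](C)Cc3ccc(OCc4ccccc4)cc3)c2OCc2ccccc2)cc1
F7 | step 10 | 1-[2,4,6-tris(benzyloxy)-3-[(1R,2R,3S)-4-[4-(benzyloxy)phenyl]-1-(4-hydroxyphenyl)-2,3-dimethylbutyl]phenyl]-3-(4-methoxyphenyl)propan-1-one | COc1ccc(CCC(=O)c2c(OCc3ccccc3)cc(OCc3ccccc3)c([C@@H](c3ccc(O)cc3)[C@H](C)[C@@H](C)Cc3ccc(OCc4ccccc4)cc3)c2OCc2ccccc2)cc1
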